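Assumption: the chain is numbered from the ketone carbon (C1) to the carbon bonded to ring B (C11); 1,3,5-tris(benzyloxy)benzene, undec-10-enal and cyclohex-2-en-1-one are taken as purchasable. The atom counts of the key-step precursor and product were checked against the target (eleven chain carbons) and needed no correction.

## Structural features

The target is 11-(2-hydroxyphenyl)-1-(2,4,6-trihydroxyphenyl)undecan-1-one, C23H30O5: two benzene rings joined by an unbranched chain of eleven carbons, a ketone carbon C1 followed by ten methylenes. Ring A is a phloroglucinol that carries the C1 acyl group between two of its hydroxyls. Ring B is a phenol whose hydroxyl-bearing carbon is the direct neighbour of the carbon bonded to C11. There is no stereocentre, so no stereocentres stand next to each other; the only stereocentre in the route is a transient racemic carbinol. The fragile parts are the free acylphloroglucinol (acidic, easily oxidized in base, nucleophilic at its two open ring carbons) and, on the way, any benzylic carbinol flanked by two ortho alkoxy groups, which ionizes readily. The real difficulty is regiochemical and chemoselective: the chain must sit ortho, not para, to the ring B hydroxyl; ring A must be acylated once; and the two chain ends must be told apart across nine inert methylenes. The key step uses the fact that the C–OH carbon and the chain-bearing carbon of ring B correspond to the carbonyl carbon and the alpha carbon of cyclohex-2-en-1-one. A Morita–Baylis–Hillman adduct of that enone with an aldehyde at C11 has the oxidation level of the ortho-alkylphenol plus water, so ring B can be completed by loss of water alone.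

## Logic of the disconnections

13 to 12. The three O–CH2Ph bonds on ring A are cut. The free acylphloroglucinol is the most reactive part of 13 and is uncovered last; 12 differs from 13 only by three ether groups. The gain is a ring A that is inert from the first step onward. The forward step must cleave the ethers without reducing the C1 ketone or either arene.

12 to 10, through 11. No skeletal bond is cut. Ring B is taken back, by formal addition of water, from a phenol to a beta-hydroxy enone, with 11 as the half-way dienone. The hydroxyl carbon of ring B and its neighbour thereby become a carbonyl carbon and a nucleophilic alpha carbon, which opens the next cut. The ortho pattern no longer has to be found on an arene, because it is built into a six-membered enone. The forward step must lose water and shift two hydrogens without an oxidant and without disturbing the benzyl ethers.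

10 to 8 and 9. The bond between C11 and the ring carbon next to the carbonyl is cut. This is the strategic cut: it splits 10 into the commercial six-carbon ring 9 and the linear 8, which carries ring A, C1 and the whole chain. The forward step must make the bond at the alpha carbon of 9, with the aldehyde of 8 and not its C1 ketone as the electrophile, and 8 must not condense with itself.

8 to 7. No skeletal bond is cut; both carbonyl groups (C1 and C11) are traced back to hydroxyls. Both oxygens can then be introduced at the alcohol level by dependable reactions, and one operation sets both oxidation levels. The forward oxidant must convert a hindered, easily ionized benzylic carbinol and a primary alcohol together and must stop at the aldehyde. A buffered, non-acidic oxidant is therefore preferred to one that activates the carbinol as a leaving group.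

7 to 5, through 6. The C11–O bond is cut, which returns the primary alcohol to a terminal alkene. The alkene is an inert placeholder for the far chain end during the carbanion chemistry. The forward step must deliver oxygen to the terminal carbon only.

5 to 2 and 3, through 4. The bond between C1 and ring A is cut. This gives an aryl nucleophile and 3, which already holds all eleven chain carbons. The forward step needs the carbanion 4 to be generated cleanly at one defined ring carbon and to add to the aldehyde faster than it deprotonates it.

2 to 1. The C–Br bond is cut. The three open ring positions of 1 are equivalent, so one bromination marks the future acyl-bearing carbon. The forward step must stop at the monobromide.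

## Other disconnections considered

Alternative 1: The cut lies inside ring A, between the acyl-bearing carbon and one hydroxyl-bearing neighbour, and unfolds the ring into the linear triketo ester A2, methyl 17-[2-(benzyloxy)phenyl]-3,5,7-trioxoheptadecanoate.
- Forward key step: the polyanion of A2, in methanolic KOH or with Mg(OMe)2, would close ring A by a Claisen (Dieckmann-type) attack of the C6 methylene on the ester carbon C1. Enolization would give A1, 11-[2-(benzyloxy)phenyl]-1-(2,4,6-trihydroxyphenyl)undecan-1-one, one hydrogenolysis from the target.
- In its favour: it mirrors the biosynthetic logic and makes ring A with its three hydroxyls and the acyl group in one step. Ring A needs no protection, so it uses one benzyl ether where the chosen plan uses three; on protecting-group economy it is the better plan.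
- Against it here: A2 is a 1,3,5,7-tetracarbonyl compound that must be built by acylating a polyanion of a beta,delta-diketo ester. Such a chain can also close in the aldol mode (C2 onto the C7 carbonyl, giving a resorcylate) or lactonize to a pyranone, and the outcome would depend on counter-ion and solvent.
- Comparison:
  - Structure: the ortho pattern of ring B is bought in a starting material instead of made, which is equal in outcome.
  - Mechanism: it relies on stoichiometric strong-base polyanion chemistry with three possible cyclization modes, against a catalytic, near-neutral addition with one sensible outcome.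
  - Step economy: the two plans are estimated as roughly equal.

Alternative 2: The cut is the C10–C11 bond, one carbon away from ring B.
- Forward key step: tert-butyl 2-(hydroxymethyl)phenyl carbonate A4, deprotonated by a sacrificial magnesium base such as t-BuMgCl, would pass its carbonate group to the benzylic oxygen and eliminate to the ortho-quinone methide. Conjugate addition of the chain Grignard reagent A5 at the exocyclic carbon would restore the arene and give A3, 2-{11-[tert-butyl(dimethyl)silyloxy]-11-[2,4,6-tris(benzyloxy)phenyl]undecyl}phenol.
- In its favour: ring B stays aromatic, so no aromatization step is needed. The ortho relation of hydroxyl and chain is secured as firmly as in the chosen plan (equal). The bond formation is driven by rearomatization and should be fast at low temperature; on the reliability of the carbon–carbon bond formation with an aliphatic partner it is probably the better plan.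
- Against it here: a Grignard reagent cannot carry the C1 ketone, which must travel as a silyl-protected carbinol. Desilylation and oxidation, in the presence of a free phenol, are then needed after the key step and before hydrogenolysis. A5 has to be made by magnesium insertion next to an ionizable benzylic silyl ether, the quinone methide can oligomerize, and an excess of one partner is required.
- Comparison:
  - Structure: equal control of the ortho pattern.
  - Mechanism: stoichiometric organomagnesium chemistry against organocatalysis.
  - Step economy: about two steps longer after the key step, and C1 does not stay at the ketone level; the chosen plan is the better here.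

Alternative 3: Both bonds to C1 are cut and the carbonyl carbon is supplied by carbon monoxide A9.
- Forward key step: 2-iodo-1,3,5-tris(benzyloxy)benzene A7 would add oxidatively to zerovalent palladium (Pd(PPh3)4) and A9 would insert at atmospheric pressure. The alkyl group of the B-alkyl-9-BBN A8 (made in the flask from the alkene A10 and 9-BBN, activated by K3PO4) would be transferred, and reductive elimination would give A6, 11-[2-(benzyloxy)phenyl]-1-[2,4,6-tris(benzyloxy)phenyl]undecan-1-one. One hydrogenolysis converts A6 into the target.
- In its favour: two bonds are formed in one operation, the ketone arrives at the right oxidation level with no redox adjustment, and the whole plan is estimated at about five steps. On convergence and step count it is the better plan.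
- Against it here: A7 is electron-rich and flanked by two ortho benzyloxy groups, so oxidative addition and insertion of A9 should be slow. Direct alkyl–aryl coupling without A9, or beta-hydride elimination, could then compete. A toxic gas has to be handled, a point of safety on which the chosen plan is the better.
- Comparison:
  - Structure: the ortho pattern of ring B is again bought (equal).
  - Mechanism: a three-component catalytic cycle whose insertion and transmetalation rates must be balanced, against a two-component organocatalytic addition.
  - Step economy: better than the chosen plan. The chosen plan is kept because the selectivity of its key step does not depend on a doubly ortho-substituted aryl palladium species.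

Key step: step 5

## Route

Step 1
Reactants: 1 1,3,5-tris(benzyloxy)benzene
Product: 2 2-bromo-1,3,5-tris(benzyloxy)benzene
Conditions: NBS (1.0 equiv), CH2Cl2, −78 → 0 °C, dark
Reagents that add atoms: N-bromosuccinimide, O=C1CCC(=O)N1Br
Why: Electrophilic aromatic bromination; the three open ring positions of 1 are equivalent and each is activated by two ortho and one para alkoxy group. The first bromine deactivates the ring enough for one equivalent of reagent at low temperature to stop at the monobromide.

Step 2
Reactants: 2 2-bromo-1,3,5-tris(benzyloxy)benzene; 3 undec-10-enal
Product: 5 1-[2,4,6-tris(benzyloxy)phenyl]undec-10-en-1-ol (racemic), via aryllithium 4 (not isolated)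
Conditions: n-BuLi (1.05 equiv), THF, −78 °C, 20 min; then 3 (1.1 equiv), −78 → −30 °C; H2O
Reagents that add atoms: none
Why: Bromine–lithium exchange is fast at −78 °C and fixes the carbanion at the former C–Br carbon; the aryllithium 4 then adds 1,2 to the aldehyde of 3 (organolithium addition to a carbonyl group). The carbinol stereocentre forms without control, as a racemate, and is removed in step 4.

Step 3
Reactants: 5 1-[2,4,6-tris(benzyloxy)phenyl]undec-10-en-1-ol
Product: 7 1-[2,4,6-tris(benzyloxy)phenyl]undecane-1,11-diol (racemic), via B-alkyl-9-BBN adduct 6 (not isolated)
Conditions: 9-BBN (2.5 equiv), THF, 0 °C → rt; then 3 M aq NaOH, 30% H2O2, 0 °C → rt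
Reagents that add atoms: hydrogen peroxide, OO
Why: Hydroboration–oxidation; the bulky dialkylborane places boron on the terminal carbon, and alkaline peroxide replaces the C–B bond by C–OH, giving the anti-Markovnikov primary alcohol. The excess of reagent allows for any borylation of the free hydroxyl, whose B–O bond is hydrolysed in the same work-up; no stereocentre is created.

Step 4
Reactants: 7 1-[2,4,6-tris(benzyloxy)phenyl]undecane-1,11-diol
Product: 8 11-oxo-11-[2,4,6-tris(benzyloxy)phenyl]undecanal
Conditions: Dess–Martin periodinane (2.6 equiv), pyridine (6 equiv), CH2Cl2, 0 °C → rt
Reagents that add atoms: none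
Why: Dess–Martin oxidation; both hydroxyls exchange onto iodine and lose their carbinol hydrogen, the primary one stopping at the aldehyde. The pyridine-buffered medium is chosen because the di-ortho-alkoxy benzylic carbinol ionizes easily; the racemic stereocentre disappears here.

Step 5
Reactants: 8 11-oxo-11-[2,4,6-tris(benzyloxy)phenyl]undecanal; 9 cyclohex-2-en-1-one
Product: 10 2-{1-hydroxy-11-oxo-11-[2,4,6-tris(benzyloxy)phenyl]undecyl}cyclohex-2-en-1-one (racemic)
Conditions: 9 (3 equiv), PBu3 (0.2 equiv), racemic 1,1'-bi-2-naphthol (0.1 equiv), THF, rt, Ar
Reagents that add atoms: none
Why: PBu3 adds to the beta carbon of 9 to give a beta-phosphonium enolate, whose alpha carbon attacks the aldehyde carbon of 8 (chain C11) in an aldol step; the bi-naphthol, a hydrogen-bond donor, activates the aldehyde and relays the proton from the alpha carbon to the alkoxide, after which E1cB loss of PBu3 restores the enone in 10. The closest known reaction type is the phosphine/phenol co-catalysed Morita–Baylis–Hillman reaction of cyclic enones with enolizable aliphatic aldehydes. One skeletal bond is formed and no ring is closed, so no mode of ring closure has to be considered. The carbinol carbon is the single new stereocentre; nothing controls it, it should form as a racemate, and this does not matter because the centre is erased in step 6. The step needs chemoselectivity for the aldehyde over the C1 ketone: that ketone is a di-ortho-benzyloxy aryl ketone, twisted out of plane and screened on both faces, and unactivated ketones are poor acceptors in this reaction in any case. It also needs the aldol self-condensation of 8 to stay slow, which the weakly basic nucleophilic catalyst and the excess of 9 should secure. The benzyl ethers are inert to the catalyst.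

Step 6
Reactants: 10 2-{1-hydroxy-11-oxo-11-[2,4,6-tris(benzyloxy)phenyl]undecyl}cyclohex-2-en-1-one
Product: 12 11-(2-hydroxyphenyl)-1-[2,4,6-tris(benzyloxy)phenyl]undecan-1-one, via exocyclic dienone 11 (not isolated)
Conditions: p-toluenesulfonic acid monohydrate (0.2 equiv), toluene, 90 °C
Reagents that add atoms: none
Why: Dehydrative aromatization of a cyclohexenone Morita–Baylis–Hillman carbinol: acid-catalysed loss of water from the beta-hydroxy enone through its dienol gives dienone 11, whose enol is protonated at the exocyclic carbon and then loses a ring proton to reach the arene. The sequence is an isomerization plus loss of water, needs no oxidant, is driven by the aromatic stabilization of ring B and deletes the racemic stereocentre; aryl benzyl ethers should tolerate the catalytic sulfonic acid.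

Step 7
Reactants: 12 11-(2-hydroxyphenyl)-1-[2,4,6-tris(benzyloxy)phenyl]undecan-1-one
Product: 13 11-(2-hydroxyphenyl)-1-(2,4,6-trihydroxyphenyl)undecan-1-one
Conditions: H2 (1 atm), 10% Pd/C, EtOAc–MeOH (1:1), rt
Reagents that add atoms: none
Why: Catalytic hydrogenolysis of the three benzyl aryl ethers. The ketone is deactivated by three oxygen donors and, once the ortho hydroxyls are free, held in a hydrogen bond, so neither it nor the two phenol rings should be reduced at atmospheric pressure and room temperature.

## Compound list

1 | 1,3,5-tris(benzyloxy)benzene | c1(OCc2ccccc2)cc(OCc2ccccc2)cc(OCc2ccccc2)c1 | starting material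
2 | 2-bromo-1,3,5-tris(benzyloxy)benzene | Brc1c(OCc2ccccc2)cc(OCc2ccccc2)cc1OCc1ccccc1 | intermediate
3 | undec-10-enal | C=CCCCCCCCCC=O | starting material
4 | [2,4,6-tris(benzyloxy)phenyl]lithium (formed in the flask) | [Li]c1c(OCc2ccccc2)cc(OCc2ccccc2)cc1OCc1ccccc1 | intermediate
5 | 1-[2,4,6-tris(benzyloxy)phenyl]undec-10-en-1-ol (racemic) | C=CCCCCCCCCC(O)c1c(OCc2ccccc2)cc(OCc2ccccc2)cc1OCc1ccccc1 | intermediate
6 | 11-(9-borabicyclo[3.3.1]nonan-9-yl)-1-[2,4,6-tris(benzyloxy)phenyl]undecan-1-ol (racemic, formed in the flask) | OC(CCCCCCCCCCB1C2CCCC1CCC2)c1c(OCc2ccccc2)cc(OCc2ccccc2)cc1OCc1ccccc1 | intermediate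
7 | 1-[2,4,6-tris(benzyloxy)phenyl]undecane-1,11-diol (racemic) | OCCCCCCCCCCC(O)c1c(OCc2ccccc2)cc(OCc2ccccc2)cc1OCc1ccccc1 | intermediate
8 | 11-oxo-11-[2,4,6-tris(benzyloxy)phenyl]undecanal | O=CCCCCCCCCCC(=O)c1c(OCc2ccccc2)cc(OCc2ccccc2)cc1OCc1ccccc1 | intermediate
9 | cyclohex-2-en-1-one | O=C1C=CCCC1 | starting material
10 | 2-{1-hydroxy-11-oxo-11-[2,4,6-tris(benzyloxy)phenyl]undecyl}cyclohex-2-en-1-one (racemic) | O=C1CCCC=C1C(O)CCCCCCCCCC(=O)c1c(OCc2ccccc2)cc(OCc2ccccc2)cc1OCc1ccccc1 | intermediate
11 | 2-{11-oxo-11-[2,4,6-tris(benzyloxy)phenyl]undecylidene}cyclohex-3-en-1-one (exocyclic alkene geometry not defined, formed in the flask) | O=C1CCC=CC1=CCCCCCCCCCC(=O)c1c(OCc2ccccc2)cc(OCc2ccccc2)cc1OCc1ccccc1 | intermediate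
12 | 11-(2-hydroxyphenyl)-1-[2,4,6-tris(benzyloxy)phenyl]undecan-1-one | O=C(CCCCCCCCCCc1ccccc1O)c1c(OCc2ccccc2)cc(OCc2ccccc2)cc1OCc1ccccc1 | intermediate
13 | 11-(2-hydroxyphenyl)-1-(2,4,6-trihydroxyphenyl)undecan-1-one (no stereocentre) | O=C(CCCCCCCCCCc1ccccc1O)c1c(O)cc(O)cc1O | target

## Step count and least certain steps

Total step count: 7. Longest linear sequence: 7 steps (1 → 2 → 5 → 7 → 8 → 10 → 12 → 13); 3 and 9 enter as purchased materials.

Step 5 (key step). The most likely failure is slow turnover with the enolizable aliphatic aldehyde, so that the reaction stalls while phosphine-catalysed self-dimerization of 9 (Rauhut–Currier) and slow aldol self-condensation of 8 consume material. The fallback replaces the non-aromatic ring B nucleophile by an aromatic one and sets out from 8. [2-(Benzyloxy)phenyl]magnesium bromide F1, made from 1-(benzyloxy)-2-bromobenzene and Mg in THF, should add at −78 °C to the aldehyde only and give 11-[2-(benzyloxy)phenyl]-11-hydroxy-1-[2,4,6-tris(benzyloxy)phenyl]undecan-1-one F2 after quenching with water. Hydrogenation over Pd/C in EtOAc–AcOH should then remove the benzylic hydroxyl together with the four benzyl ethers. The route is rejoined at 13, and 10, 11 and 12 are bypassed.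

Step 6. The isomerization may stop at the dienone stage, because the secondary alkyl carbinol has no aryl group to assist loss of water. Prolonged heating with acid could then cause migration or loss of benzyl groups, or oligomerization of the dienone. The fallback changes from acid catalysis to leaving-group activation followed by base and sets out from 10. Acetylation (Ac2O, pyridine, 4-(dimethylamino)pyridine, CH2Cl2) should give 1-(6-oxocyclohex-1-en-1-yl)-11-oxo-11-[2,4,6-tris(benzyloxy)phenyl]undecyl acetate F3. DBU in MeCN at 60 °C should remove a gamma proton, expel acetate in an E1cB step to give 11, and carry the proton shifts on to the phenoxide. Acidic work-up rejoins the route at 12.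

Step 2. The aryllithium may transfer its charge to a benzylic OCH2 position, followed by Wittig rearrangement, or may deprotonate the aldehyde instead of adding, which returns 1. The fallback reverses the polarity of the C1–ring A bond formation and sets out from 1. Vilsmeier–Haack formylation (POCl3, DMF, 0 °C → rt) should give the iminium salt N,N-dimethyl-1-[2,4,6-tris(benzyloxy)phenyl]methaniminium chloride F4, which aqueous NaOH work-up hydrolyses to 2,4,6-tris(benzyloxy)benzaldehyde F5. Dec-9-en-1-ylmagnesium bromide F6, made from 10-bromodec-1-ene and Mg in THF, should add to F5 and, after quenching with water, rejoin the route at 5; 2 and 4 are bypassed.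

Step 4. The acetic acid released may ionize the di-ortho-alkoxy benzylic carbinol, leading to elimination toward a styrene, and the hindered secondary alcohol may oxidize incompletely. The fallback separates the two oxidations by mechanism and sets out from 7. Activated MnO2 in CH2Cl2 at rt should oxidize only the benzylic carbinol, on a neutral surface, to 11-hydroxy-1-[2,4,6-tris(benzyloxy)phenyl]undecan-1-one F7. The remaining primary alcohol, now free of any acid-sensitive neighbour, should be oxidized under Parikh–Doering conditions (SO3·pyridine, DMSO, i-Pr2NEt, 0 °C), which rejoins the route at 8.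

## Further compounds

F1 | step 5 | [2-(benzyloxy)phenyl]magnesium bromide | Br[Mg]c1ccccc1OCc1ccccc1
F2 | step 5 | 11-[2-(benzyloxy)phenyl]-11-hydroxy-1-[2,4,6-tris(benzyloxy)phenyl]undecan-1-one (racemic) | OC(CCCCCCCCCC(=O)c1c(OCc2ccccc2)cc(OCc2ccccc2)cc1OCc1ccccc1)c1ccccc1OCc1ccccc1
F3 | step 6 | 1-(6-oxocyclohex-1-en-1-yl)-11-oxo-11-[2,4,6-tris(benzyloxy)phenyl]undecyl acetate (racemic) | CC(=O)OC(CCCCCCCCCC(=O)c1c(OCc2ccccc2)cc(OCc2ccccc2)cc1OCc1ccccc1)C1=CCCCC1=O
F4 | step 2 | N,N-dimethyl-1-[2,4,6-tris(benzyloxy)phenyl]methaniminium chloride | C[N+](C)=Cc1c(OCc2ccccc2)cc(OCc2ccccc2)cc1OCc1ccccc1.[Cl-]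
F5 | step 2 | 2,4,6-tris(benzyloxy)benzaldehyde | O=Cc1c(OCc2ccccc2)cc(OCc2ccccc2)cc1OCc1ccccc1
F6 | step 2 | dec-9-en-1-ylmagnesium bromide | C=CCCCCCCCC[Mg]Br
F7 | step 4 | 11-hydroxy-1-[2,4,6-tris(benzyloxy)phenyl]undecan-1-one | OCCCCCCCCCCC(=O)c1c(OCc2ccccc2)cc(OCc2ccccc2)cc1OCc1ccccc1
A1 | alternative 1 | 11-[2-(benzyloxy)phenyl]-1-(2,4,6-trihydroxyphenyl)undecan-1-one | O=C(CCCCCCCCCCc1ccccc1OCc1ccccc1)c1c(O)cc(O)cc1O
A2 | alternative 1 | methyl 17-[2-(benzyloxy)phenyl]-3,5,7-trioxoheptadecanoate | COC(=O)CC(=O)CC(=O)CC(=O)CCCCCCCCCCc1ccccc1OCc1ccccc1
A3 | alternative 2 | 2-{11-[tert-butyl(dimethyl)silyloxy]-11-[2,4,6-tris(benzyloxy)phenyl]undecyl}phenol (racemic) | Oc1ccccc1CCCCCCCCCCC(O[Si](C)(C)C(C)(C)C)c1c(OCc2ccccc2)cc(OCc2ccccc2)cc1OCc1ccccc1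
A4 | alternative 2 | tert-butyl 2-(hydroxymethyl)phenyl carbonate | CC(C)(C)OC(=O)Oc1ccccc1CO
A5 | alternative 2 | {10-[tert-butyl(dimethyl)silyloxy]-10-[2,4,6-tris(benzyloxy)phenyl]decyl}magnesium bromide (racemic) | Br[Mg]CCCCCCCCCC(O[Si](C)(C)C(C)(C)C)c1c(OCc2ccccc2)cc(OCc2ccccc2)cc1OCc1ccccc1
A6 | alternative 3 | 11-[2-(benzyloxy)phenyl]-1-[2,4,6-tris(benzyloxy)phenyl]undecan-1-one | O=C(CCCCCCCCCCc1ccccc1OCc1ccccc1)c1c(OCc2ccccc2)cc(OCc2ccccc2)cc1OCc1ccccc1
A7 | alternative 3 | 2-iodo-1,3,5-tris(benzyloxy)benzene | Ic1c(OCc2ccccc2)cc(OCc2ccccc2)cc1OCc1ccccc1
A8 | alternative 3 | 9-{10-[2-(benzyloxy)phenyl]decyl}-9-borabicyclo[3.3.1]nonane | C(CCCCCCCCCc1ccccc1OCc1ccccc1)B1C2CCCC1CCC2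
A9 | alternative 3 | carbon monoxide | [C-]#[O+]
A10 | alternative 3 | 1-(benzyloxy)-2-(dec-9-en-1-yl)benzene | C=CCCCCCCCCc1ccccc1OCc1ccccc1
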